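The flavanone is cut through ring C at C3–C4 and O1–C2. This gives a ring A salicylaldehyde, with C4 as the formyl carbon, O1 as a free phenol and the chiral C8 side chain in place, and a ring B arylacetylene that supplies C2 and C3. The key step exploits the ortho relation of the C4 carbonyl and O1 on ring A: O1 first steers rhodium into the aldehyde C–H bond for alkyne hydroacylation (C3–C4), then closes ring C by oxa-Michael addition to C2 under a chiral catalyst, all in one flask. The side-chain centre comes from an Evans prenylation, and lactonisation onto an ortho oxygen singles out O1.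

Key step: step 11

Remarks: TBS = tert-butyldimethylsilyl; flavanone numbering (O1, C2, C3, C4, C4a, C5–C8, C8a) is used for the target.
Assumption: the thiourea, quinine- or quinidine-derived, is used as the pseudoenantiomer that favours the (2S) epimer with this substrate.

Step 1
Reactants: 1 2,4,6-trihydroxybenzaldehyde
Product: 2 2,4,6-tris(TBS-oxy)benzaldehyde
Conditions: TBSCl, imidazole, DMAP (cat.), DMF, rt to 40 °C
Reagents that add atoms: tert-butyldimethylsilyl chloride, CC(C)(C)[Si](C)(C)Cl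
Why: Silyl ether formation at all three phenols; excess reagent and DMAP should overcome the hydrogen bonding of the two ortho hydroxyls to the aldehyde.

Step 2
Reactants: 3 (4R)-4-benzyl-1,3-oxazolidin-2-one; 4 (diethoxyphosphoryl)acetic acid
Product: 6 (4R)-4-benzyl-3-[(diethoxyphosphoryl)acetyl]-1,3-oxazolidin-2-one, via mixed pivalic anhydride 5 (not isolated)
Conditions: t-BuCOCl, Et3N, THF, −20 °C; then 3, LiCl, rt
Reagents that add atoms: none
Why: N-Acylation of the oxazolidinone through a mixed anhydride, which should be attacked at the less hindered phosphonoacetyl carbonyl.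

Step 3
Reactants: 2 2,4,6-tris(TBS-oxy)benzaldehyde; 6 phosphonate imide
Product: 7 (4R)-4-benzyl-3-{(2E)-3-[2,4,6-tris(TBS-oxy)phenyl]prop-2-enoyl}-1,3-oxazolidin-2-one
Conditions: LiCl, iPr2NEt, MeCN, rt
Reagents that add atoms: none
Why: Horner–Wadsworth–Emmons olefination under Masamune–Roush conditions should give the (E)-enimide with a base mild enough for aryl silyl ethers.

Step 4
Reactants: 7 (E)-enimide
Product: 8 (4R)-4-benzyl-3-{3-[2,4,6-tris(TBS-oxy)phenyl]propanoyl}-1,3-oxazolidin-2-one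
Conditions: H2 (1 atm), Pd/C, EtOAc, rt
Reagents that add atoms: none
Why: Catalytic hydrogenation of the conjugated C=C bond; aryl silyl ethers and the C-benzyl group of the auxiliary should be inert.

Step 5
Reactants: 8 saturated imide
Product: 9 (4R)-4-benzyl-3-[(2R)-5-methyl-2-{[2,4,6-tris(TBS-oxy)phenyl]methyl}hex-4-enoyl]-1,3-oxazolidin-2-one
Conditions: NaN(SiMe3)2, THF, −78 °C; prenyl bromide, −78 to −40 °C
Reagents that add atoms: prenyl bromide (1-bromo-3-methylbut-2-ene), CC(C)=CCBr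
Why: Evans asymmetric alkylation; the chelated (Z)-sodium enolate should be prenylated on the face opposite the benzyl group of the (R)-auxiliary, which sets the (R) centre of the side chain.

Step 6
Reactants: 9 prenylated imide
Product: 11 (3R)-5,7-dihydroxy-3-(3-methylbut-2-en-1-yl)-3,4-dihydro-2H-chromen-2-one, via triol imide 10 (not isolated)
Conditions: Et3N·3HF, Et3N, MeCN, rt to 40 °C
Reagents that add atoms: none
Why: Fluoride desilylation frees the three phenols and one of the two equivalent ortho phenols should then displace the auxiliary by 6-exo-trig transacylation (lactonisation), which marks the future O1 and leaves the stereocentre untouched in the buffered medium.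

Step 7
Reactants: 11 dihydroxy lactone
Product: 12 (3R)-5,7-bis(TBS-oxy)-3-(3-methylbut-2-en-1-yl)-3,4-dihydro-2H-chromen-2-one
Conditions: TBSOTf, 2,6-lutidine, CH2Cl2, −78 to 0 °C
Reagents that add atoms: tert-butyldimethylsilyl triflate, CC(C)(C)[Si](C)(C)OS(=O)(=O)C(F)(F)F
Why: Silylation of the two remaining phenols (future O5 and O7) with a silyl triflate and a hindered base that cannot open the aryl lactone.

Step 8
Reactants: 12 bis-silyl lactone
Product: 14 2-[(2R)-2-(2-hydroxypropan-2-yl)-5-methylhex-4-en-1-yl]-3,5-bis(TBS-oxy)phenol, via methyl ketone 13 (not isolated)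
Conditions: MeMgBr, LaCl3·2LiCl (cat.), THF, −20 to 0 °C
Reagents that add atoms: methylmagnesium bromide, C[Mg]Br
Why: Double Grignard addition to the aryl lactone gives the tertiary alcohol and releases the O1 phenol; the lanthanum salt favours addition over enolisation, so the adjacent stereocentre should be kept.

Step 9
Reactants: 14 phenol
Product: 16 2-hydroxy-3-[(2R)-2-(2-hydroxypropan-2-yl)-5-methylhex-4-en-1-yl]-4,6-bis(TBS-oxy)benzaldehyde, via salicyl alcohol 15 (not isolated)
Conditions: MgCl2, Et3N, (CH2O)n, THF, reflux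
Reagents that add atoms: paraformaldehyde (as formaldehyde), C=O
Why: Casnati–Skattebøl ortho-formylation; the magnesium phenoxide delivers formaldehyde only to the one free ortho position and a second formaldehyde oxidises the benzylic alkoxide by hydride transfer, so the formyl group should enter next to O1 only.

Step 10
Reactants: 2 2,4,6-tris(TBS-oxy)benzaldehyde
Product: 17 2-ethynyl-1,3,5-tris(TBS-oxy)benzene
Conditions: Me3SiCHN2, n-BuLi, THF, −78 °C to rt
Reagents that add atoms: trimethylsilyldiazomethane, C[Si](C)(C)C=[N+]=[N-]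
Why: Colvin homologation; addition of lithiated trimethylsilyldiazomethane, Peterson elimination and 1,2-hydrogen shift of the alkylidene carbene should give the terminal alkyne without the carbonate and methanol that would cleave aryl silyl ethers.

Step 11
Reactants: 16 salicylaldehyde; 17 arylacetylene
Product: 19 (2S)-8-[(2R)-2-(2-hydroxypropan-2-yl)-5-methylhex-4-en-1-yl]-5,7-bis(TBS-oxy)-2-[2,4,6-tris(TBS-oxy)phenyl]-2,3-dihydro-4H-chromen-4-one, via chalcone 18 (not isolated)
Conditions: [Rh(cod)Cl]2 (cat.), Fe(C5H4PPh2)2 (dppf, cat.), Na2CO3 (cat.), toluene, 80 °C; then 0 °C, N-[3,5-bis(trifluoromethyl)phenyl]thiourea of 9-amino-9-deoxy-epi-quinine or 9-amino-9-deoxy-epi-quinidine (cat.; pseudoenantiomer matched to the required C2 configuration)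
Reagents that add atoms: none
Why: The phenoxide O1 of 16 chelates monovalent rhodium, which inserts into the aldehyde C–H bond; the acyl rhodium hydride hydrometalates 17 with hydride on the internal carbon, and reductive elimination forms C3–C4 of chalcone 18, whose O1 then adds to the enone β-carbon to form O1–C2. The closest known reaction type is the rhodium-catalysed tandem alkyne hydroacylation of salicylaldehydes and oxa-Michael addition to chroman-4-ones, joined here to the cinchona-thiourea-catalysed cyclisation of 2'-hydroxychalcones to flavanones. Ring C is closed by a 6-endo-trig oxa-Michael addition. C2 is set in that closure by the chiral bifunctional catalyst (thiourea on the enone carbonyl, quinuclidine on the phenol), the side-chain centre being too remote to bias it; the closure is run cold and stopped before reversible ring opening can level the two C2 epimers, which are diastereomers and can be separated. The hydroacylation needs linear regioselectivity, which the two ortho silyloxy groups and the electron-rich aryl of 17 should secure by keeping rhodium on the terminal carbon; chelation by O1 should outrun decarbonylation, and closure through O1 alone is secured because O5 and O7 are silylated.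

Step 12
Reactants: 19 penta-silyl flavanone
Product: 20 (2S)-5,7-dihydroxy-8-[(2R)-2-(2-hydroxypropan-2-yl)-5-methylhex-4-en-1-yl]-2-(2,4,6-trihydroxyphenyl)-2,3-dihydro-4H-chromen-4-one
Conditions: HF·pyridine, pyridine, THF, 0 °C to rt
Reagents that add atoms: none
Why: Buffered fluoride cleavage of the five aryl silyl ethers under non-basic conditions, which should avoid ring opening of the flavanone (C2 epimerisation) and ionisation of the tertiary alcohol.

Compound list

1 | 2,4,6-trihydroxybenzaldehyde | O=Cc1c(O)cc(O)cc1O | starting material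
2 | 2,4,6-tris(TBS-oxy)benzaldehyde | O=Cc1c(O[Si](C)(C)C(C)(C)C)cc(O[Si](C)(C)C(C)(C)C)cc1O[Si](C)(C)C(C)(C)C | intermediate
3 | (4R)-4-benzyl-1,3-oxazolidin-2-one | O=C1N[C@H](Cc2ccccc2)CO1 | starting material
4 | (diethoxyphosphoryl)acetic acid | CCOP(=O)(CC(=O)O)OCC | starting material
5 | (diethoxyphosphoryl)acetic pivalic anhydride | CCOP(=O)(CC(=O)OC(=O)C(C)(C)C)OCC | intermediate
6 | (4R)-4-benzyl-3-[(diethoxyphosphoryl)acetyl]-1,3-oxazolidin-2-one | CCOP(=O)(CC(=O)N1[C@H](Cc2ccccc2)COC1=O)OCC | intermediate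
7 | (4R)-4-benzyl-3-{(2E)-3-[2,4,6-tris(TBS-oxy)phenyl]prop-2-enoyl}-1,3-oxazolidin-2-one | O=C(/C=C/c1c(O[Si](C)(C)C(C)(C)C)cc(O[Si](C)(C)C(C)(C)C)cc1O[Si](C)(C)C(C)(C)C)N1[C@H](Cc2ccccc2)COC1=O | intermediate
8 | (4R)-4-benzyl-3-{3-[2,4,6-tris(TBS-oxy)phenyl]propanoyl}-1,3-oxazolidin-2-one | O=C(CCc1c(O[Si](C)(C)C(C)(C)C)cc(O[Si](C)(C)C(C)(C)C)cc1O[Si](C)(C)C(C)(C)C)N1[C@H](Cc2ccccc2)COC1=O | intermediate
9 | (4R)-4-benzyl-3-[(2R)-5-methyl-2-{[2,4,6-tris(TBS-oxy)phenyl]methyl}hex-4-enoyl]-1,3-oxazolidin-2-one | CC(C)=CC[C@H](Cc1c(O[Si](C)(C)C(C)(C)C)cc(O[Si](C)(C)C(C)(C)C)cc1O[Si](C)(C)C(C)(C)C)C(=O)N1[C@H](Cc2ccccc2)COC1=O | intermediate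
10 | (4R)-4-benzyl-3-{(2R)-5-methyl-2-[(2,4,6-trihydroxyphenyl)methyl]hex-4-enoyl}-1,3-oxazolidin-2-one | CC(C)=CC[C@H](Cc1c(O)cc(O)cc1O)C(=O)N1[C@H](Cc2ccccc2)COC1=O | intermediate
11 | (3R)-5,7-dihydroxy-3-(3-methylbut-2-en-1-yl)-3,4-dihydro-2H-chromen-2-one | CC(C)=CC[C@@H]1Cc2c(O)cc(O)cc2OC1=O | intermediate
12 | (3R)-5,7-bis(TBS-oxy)-3-(3-methylbut-2-en-1-yl)-3,4-dihydro-2H-chromen-2-one | CC(C)=CC[C@@H]1Cc2c(O[Si](C)(C)C(C)(C)C)cc(O[Si](C)(C)C(C)(C)C)cc2OC1=O | intermediate
13 | (3R)-3-{[2-hydroxy-4,6-bis(TBS-oxy)phenyl]methyl}-6-methylhept-5-en-2-one | CC(C)=CC[C@H](Cc1c(O)cc(O[Si](C)(C)C(C)(C)C)cc1O[Si](C)(C)C(C)(C)C)C(C)=O | intermediate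
14 | 2-[(2R)-2-(2-hydroxypropan-2-yl)-5-methylhex-4-en-1-yl]-3,5-bis(TBS-oxy)phenol | CC(C)=CC[C@H](Cc1c(O)cc(O[Si](C)(C)C(C)(C)C)cc1O[Si](C)(C)C(C)(C)C)C(C)(C)O | intermediate
15 | 2-(hydroxymethyl)-6-[(2R)-2-(2-hydroxypropan-2-yl)-5-methylhex-4-en-1-yl]-3,5-bis(TBS-oxy)phenol | CC(C)=CC[C@H](Cc1c(O)c(CO)c(O[Si](C)(C)C(C)(C)C)cc1O[Si](C)(C)C(C)(C)C)C(C)(C)O | intermediate
16 | 2-hydroxy-3-[(2R)-2-(2-hydroxypropan-2-yl)-5-methylhex-4-en-1-yl]-4,6-bis(TBS-oxy)benzaldehyde | CC(C)=CC[C@H](Cc1c(O)c(C=O)c(O[Si](C)(C)C(C)(C)C)cc1O[Si](C)(C)C(C)(C)C)C(C)(C)O | intermediate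
17 | 2-ethynyl-1,3,5-tris(TBS-oxy)benzene | C#Cc1c(O[Si](C)(C)C(C)(C)C)cc(O[Si](C)(C)C(C)(C)C)cc1O[Si](C)(C)C(C)(C)C | intermediate
18 | (2E)-1-{2-hydroxy-3-[(2R)-2-(2-hydroxypropan-2-yl)-5-methylhex-4-en-1-yl]-4,6-bis(TBS-oxy)phenyl}-3-[2,4,6-tris(TBS-oxy)phenyl]prop-2-en-1-one | CC(C)=CC[C@H](Cc1c(O)c(C(=O)/C=C/c2c(O[Si](C)(C)C(C)(C)C)cc(O[Si](C)(C)C(C)(C)C)cc2O[Si](C)(C)C(C)(C)C)c(O[Si](C)(C)C(C)(C)C)cc1O[Si](C)(C)C(C)(C)C)C(C)(C)O | intermediate
19 | (2S)-8-[(2R)-2-(2-hydroxypropan-2-yl)-5-methylhex-4-en-1-yl]-5,7-bis(TBS-oxy)-2-[2,4,6-tris(TBS-oxy)phenyl]-2,3-dihydro-4H-chromen-4-one | CC(C)=CC[C@H](Cc1c(O[Si](C)(C)C(C)(C)C)cc(O[Si](C)(C)C(C)(C)C)c2c1O[C@H](c1c(O[Si](C)(C)C(C)(C)C)cc(O[Si](C)(C)C(C)(C)C)cc1O[Si](C)(C)C(C)(C)C)CC2=O)C(C)(C)O | intermediate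
20 | (2S)-5,7-dihydroxy-8-[(2R)-2-(2-hydroxypropan-2-yl)-5-methylhex-4-en-1-yl]-2-(2,4,6-trihydroxyphenyl)-2,3-dihydro-4H-chromen-4-one | CC(C)=CC[C@H](Cc1c(O)cc(O)c2c1O[C@H](c1c(O)cc(O)cc1O)CC2=O)C(C)(C)O | target

Total step count: 12. Longest linear sequence: 10 steps (steps 1, 3, 4, 5, 6, 7, 8, 9, 11, 12).

Steps most likely to fail

Step 11. The acyl rhodium hydride from the doubly ortho-substituted aldehyde may lose CO or insert the hindered alkyne too slowly, and the closure may show poor facial selectivity at C2 or lose it by reversible ring opening. The fallback sets out from 16 and 17 and comes back at 19. Both hydroxyls of 16 are deprotonated with LiN(SiMe3)2, and the lithium acetylide of 17 (n-BuLi, THF, −78 °C) is added to the aldehyde to give the propargylic alcohol F1 as a mixture of carbinol epimers. NaAlH2(OCH2CH2OMe)2 in THF should reduce it by alkoxide-directed trans-hydroalumination to the (E)-allylic alcohol F2. MnO2 in CH2Cl2 oxidises F2 to chalcone 18, now isolated. Catalytic DBU closes 18 to 19 and its (2R) epimer F3; the two are diastereomers and would be separated by chromatography, and F3 is returned through 18 by the same base and closed again.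

Step 9. Attack of the magnesium phenoxide on formaldehyde at the one free ortho position, crowded by the neighbouring silyloxy group, may be too slow, with silyl loss on long heating. The fallback sets out from 14 and comes back at 16. Boron-templated ortho-hydroxymethylation (PhB(OH)2, (CH2O)n, EtCO2H (cat.), toluene, reflux with water removal) should give the benzodioxaborin F4. Exchange with propane-1,3-diol releases salicyl alcohol 15, now isolated, and MnO2 in CH2Cl2 oxidises its benzylic alcohol to 16.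

Step 10. The alkoxide formed on addition may hand its charge to an ortho silyl group by O-to-O silyl shift instead of undergoing Peterson elimination, which would stall the homologation. The fallback sets out from 2 and comes back at 17. Corey–Fuchs olefination (CBr4, PPh3, CH2Cl2, 0 °C) gives the dibromoalkene F5, which has no alkoxide stage. n-BuLi (THF, −78 °C) then effects bromine–lithium exchange and Fritsch–Buttenberg–Wiechell rearrangement to the lithium acetylide, protonated on work-up to 17.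

Further compounds

F1 | step 11 | 1-{2-hydroxy-3-[(2R)-2-(2-hydroxypropan-2-yl)-5-methylhex-4-en-1-yl]-4,6-bis(TBS-oxy)phenyl}-3-[2,4,6-tris(TBS-oxy)phenyl]prop-2-yn-1-ol (both carbinol epimers) | CC(C)=CC[C@H](Cc1c(O)c(C(O)C#Cc2c(O[Si](C)(C)C(C)(C)C)cc(O[Si](C)(C)C(C)(C)C)cc2O[Si](C)(C)C(C)(C)C)c(O[Si](C)(C)C(C)(C)C)cc1O[Si](C)(C)C(C)(C)C)C(C)(C)O
F2 | step 11 | (2E)-1-{2-hydroxy-3-[(2R)-2-(2-hydroxypropan-2-yl)-5-methylhex-4-en-1-yl]-4,6-bis(TBS-oxy)phenyl}-3-[2,4,6-tris(TBS-oxy)phenyl]prop-2-en-1-ol (both carbinol epimers) | CC(C)=CC[C@H](Cc1c(O)c(C(O)/C=C/c2c(O[Si](C)(C)C(C)(C)C)cc(O[Si](C)(C)C(C)(C)C)cc2O[Si](C)(C)C(C)(C)C)c(O[Si](C)(C)C(C)(C)C)cc1O[Si](C)(C)C(C)(C)C)C(C)(C)O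
F3 | step 11 | (2R)-8-[(2R)-2-(2-hydroxypropan-2-yl)-5-methylhex-4-en-1-yl]-5,7-bis(TBS-oxy)-2-[2,4,6-tris(TBS-oxy)phenyl]-2,3-dihydro-4H-chromen-4-one | CC(C)=CC[C@H](Cc1c(O[Si](C)(C)C(C)(C)C)cc(O[Si](C)(C)C(C)(C)C)c2c1O[C@@H](c1c(O[Si](C)(C)C(C)(C)C)cc(O[Si](C)(C)C(C)(C)C)cc1O[Si](C)(C)C(C)(C)C)CC2=O)C(C)(C)O
F4 | step 9 | 2-{(2R)-1-[2-phenyl-5,7-bis(TBS-oxy)-4H-1,3,2-benzodioxaborin-8-yl]-5-methylhex-4-en-2-yl}propan-2-ol | CC(C)=CC[C@H](Cc1c2OB(c3ccccc3)OCc2c(O[Si](C)(C)C(C)(C)C)cc1O[Si](C)(C)C(C)(C)C)C(C)(C)O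
F5 | step 10 | 2-(2,2-dibromoethenyl)-1,3,5-tris(TBS-oxy)benzene | BrC(Br)=Cc1c(O[Si](C)(C)C(C)(C)C)cc(O[Si](C)(C)C(C)(C)C)cc1O[Si](C)(C)C(C)(C)C
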